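(The readings were computed for substances that don't exist; noise was put on by code.)

- The closed, stirred vessel takes starting material and coupling partner at one constant temperature, and each run follows the product against time.

| setting | south | south-west | east | north-west |
|---|---|---|---|---|
| starting material | 120 mM | 360 mM | 120 mM | 24.0 mM |
| coupling partner | 360 mM | 360 mM | 720 mM | 72.0 mM |
| time |  |  |  | 46 min |

- south run (time / min: [product] / mM): 7.7: 28.5; 15: 41.5; 23: 50.8; 31: 55.1; 38: 57.0; 46: 58.6
- south-west run (time / min: [product] / mM): 7.7: 80.9; 15: 118.0; 23: 139.4; 31: 152.2; 38: 157.6; 46: 160.9
- east run (time / min: [product] / mM): 7.7: 41.8; 15: 60.0; 23: 67.8; 31: 71.9; 38: 73.9; 46: 75.4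

(scatter of a reading: 0.4 mM)

- reaction order in [starting material] at the outset, round the charge of the south run, defined at two percent of the starting material turned into product (one fixed amount of product, the same in the runs compared)
- reaction order in [coupling partner] at the outset, round the charge of the south run, defined at two percent of the starting material turned into product
- product in the north-west run at 46 min, as a share of the starting material charged

- Overall: starting material + coupling partner -> product.
- Constant volume, constant temperature.
- What is held in complexes is read along with the free species.
- "The second partner" is coupling partner.
- An order is taken over about fifteen percent of the charge, up and down.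

- End state first: in the south run the gaps between the first, third and fifth readings shrink by a factor 0.278, so the product levels near 59.4 mM, an end share Y of 49.5 % of the charge.
- This reckoning reads each run as a race, pseudo-first-order in starting material: coupling has constant c, loss has constant L, Y = c/(c+L), and the curve closes on its plateau with constant λ = c+L.
- The first south reading gives λ = 0.0849 min⁻¹, so c = 0.0420 min⁻¹ and L = 0.0429 min⁻¹.
- The east run levels near 75.8 mM, a share of 63.1 %, with λ = 0.104 min⁻¹, c = 0.0658 min⁻¹ and L = 0.0384 min⁻¹.
- Doubling the partner raises c, while L reads about the same, so the mean, 0.0406 min⁻¹, serves as the loss constant, the first-order constant with which starting material leaves without giving product.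
- The south-west run levels near 166 mM and gives c = 0.0400 min⁻¹, so the order in starting material is 0.956.
- The two c values give a partner order of 0.647; carried down to the north-west charge, that yields 24.7 % at 46 min.
- The weak link is that order, read above the south charge and used below it. Reforged from the end shares, with L held equal, it reads 0.806, giving 20.0 %. The committed values are the midpoints: partner order 0.726 and 22.3 %.
- The forecast gave orders of 0.95 in starting material and 0.7 in coupling partner, and 19 % of product in the north-west run, with “Scaling by about 0.3 for fivefold less partner”, a share lower than the one reckoned here.
- The flask gives orders of 1.0 in starting material and 0.72 in coupling partner, and 22.5 % of product in the north-west run at 46 min.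

    starting material + coupling partner → product (0.3168 M⁻¹ min⁻¹)
    starting material + 2 coupling partner → product + coupling partner (0.7020 M⁻² min⁻¹)
    starting material → decomposed substrate (0.03984 min⁻¹)
    2 coupling partner ⇌ idle reagent dimer, settled at all times (10.80 M⁻¹)

- A power-law fit to the runs gives 1.61 % for the north-west run. In the north-west run, c from the committed order is 0.0131 min⁻¹, and L/c puts about 69.7 % of the charge in decomposed substrate at 46 min. In the south-west run, whose readings went into neither value of L, the loss constant 0.0406 min⁻¹ with c of 0.0400 min⁻¹ places a quarter of the charge as product at 8.69 min, and the run reaches that share at 9.14 min.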